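**Plan**

- Locants used throughout: tetralin C1–C4, C4a, C5–C8, C8a; C9 is the carbon on C3, C9′ the carbon on C2; ring B is the fused arene, ring C the pendant aryl group.
- Retrosynthesis: both CH2OH groups go back to an acid (C9) and an ester (C9′). The ring bond C1–C2 and the C1–ring C bond are then cut together, leaving a C8a aldehyde, a ring C Grignard reagent and an open-chain succinic half-ester. Last, C8a–C1 is cut (formylation of a symmetric 3,4,5-trimethoxyphenyl ring) and C2–C3 (Evans alkylation).
- Enabling feature: the free C8 hydroxyl of ring B is ortho to C8a–C1, so O8/C8/C8a/C1 can become an o-quinone methide with C1 as its electrophilic end, and C2 is α to the C9′ carbonyl, i.e. an enolate carbon.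
- Forward order: open chain with C3 set, then the formyl carbon (C1) on ring B, formyl-directed BCl3 unmasking of the C8/C7 catechol, bis-Boc protection, then a one-pot aryl addition / Boc transfer / methide formation / six-ring closure (the carbocycle is the only ring made), then reduction.
- Stereochemistry: C3 comes from (S)-4-benzyloxazolidinone; C1 and C2 come from the chair-like ring closure, and C2 is finally fixed as the thermodynamic all-trans centre by ethoxide.

Key step: step 7

Remark: compounds 1, 2 and 9 are treated as purchasable starting materials; the free catechols 7 and 13 are handled under argon.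

**Step 1**
Reactants: 1 3-(3,4,5-trimethoxyphenyl)propanoic acid; 2 (S)-4-benzyl-1,3-oxazolidin-2-one
Product: 3 (S)-4-benzyl-3-[3-(3,4,5-trimethoxyphenyl)propanoyl]-1,3-oxazolidin-2-one
Conditions: t-BuCOCl, Et3N, THF, −20 °C; then 2, LiCl, −20 → 23 °C
Reagents that add atoms: none
Why: N-acylation of the auxiliary through the mixed pivalic anhydride (LiCl/Et3N variant of the Evans acylation) is routine for 3-arylpropanoic acids and creates no stereocentre.

**Step 2**
Reactants: 3 (S)-4-benzyl-3-[3-(3,4,5-trimethoxyphenyl)propanoyl]-1,3-oxazolidin-2-one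
Product: 4 ethyl (3R)-4-[(4S)-4-benzyl-2-oxo-1,3-oxazolidin-3-yl]-4-oxo-3-[(3,4,5-trimethoxyphenyl)methyl]butanoate
Conditions: NaN(SiMe3)2, THF, −78 °C; BrCH2CO2Et, −78 → −40 °C
Reagents that add atoms: ethyl bromoacetate CCOC(=O)CBr
Why: Evans alkylation, in which the chelated (Z)-sodium enolate is attacked on the face opposite the benzyl group of the auxiliary, should set C3 (R) and attach the C2–C9′ arm.

**Step 3**
Reactants: 4 ethyl (3R)-4-[(4S)-4-benzyl-2-oxo-1,3-oxazolidin-3-yl]-4-oxo-3-[(3,4,5-trimethoxyphenyl)methyl]butanoate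
Product: 5 1-benzyl 4-ethyl (2R)-2-[(3,4,5-trimethoxyphenyl)methyl]butanedioate
Conditions: BnOH, n-BuLi, THF, −30 → 0 °C; aq. NH4Cl
Reagents that add atoms: benzyl alcohol OCc1ccccc1
Why: Transesterification of the exocyclic imide carbonyl with lithium benzyloxide (standard auxiliary removal) should free the auxiliary without epimerising C3 and leave C9 as a benzyl ester that tolerates the formylation and is cleaved by BCl3 in step 5.

**Step 4**
Reactants: 5 1-benzyl 4-ethyl (2R)-2-[(3,4,5-trimethoxyphenyl)methyl]butanedioate
Product: 6 1-benzyl 4-ethyl (2R)-2-[(2-formyl-3,4,5-trimethoxyphenyl)methyl]butanedioate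
Conditions: Cl2CHOMe, TiCl4, CH2Cl2, −78 → 0 °C; H2O
Reagents that add atoms: dichloromethyl methyl ether ClC(Cl)OC; water O
Why: Rieche formylation should give one aldehyde because the two free positions of the 3,4,5-trimethoxyphenyl ring are equivalent by symmetry and activated by the methoxy groups, placing the formyl carbon (C1) on the future C8a.

**Step 5**
Reactants: 6 1-benzyl 4-ethyl (2R)-2-[(2-formyl-3,4,5-trimethoxyphenyl)methyl]butanedioate
Product: 7 (2R)-4-ethoxy-2-[(2-formyl-3,4-dihydroxy-5-methoxyphenyl)methyl]-4-oxobutanoic acid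
Conditions: BCl3 (excess), CH2Cl2, −78 → 23 °C; H2O
Reagents that add atoms: none
Why: Chelation-directed ether cleavage, in which BCl3 bound to the formyl oxygen removes the ortho methyl (O8) and then the crowded neighbouring one (O7) through a cyclic borate as known for 2,3,4-trimethoxybenzaldehydes, should spare the para methoxy group (C6) and the ethyl ester and cleave the benzyl ester to the acid in the same operation.

**Step 6**
Reactants: 7 (2R)-4-ethoxy-2-[(2-formyl-3,4-dihydroxy-5-methoxyphenyl)methyl]-4-oxobutanoic acid
Product: 8 (2R)-2-{[3,4-bis(tert-butoxycarbonyloxy)-2-formyl-5-methoxyphenyl]methyl}-4-ethoxy-4-oxobutanoic acid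
Conditions: Boc2O, K2CO3, 18-crown-6 (cat.), THF, 0 → 23 °C; cold 1 M HCl
Reagents that add atoms: di-tert-butyl dicarbonate CC(C)(C)OC(=O)OC(=O)OC(C)(C)C
Why: Carbonate formation on both phenoxides puts on O8 the acyl group that is transferred in step 7, while the carboxylate reacts only sluggishly with Boc2O without an acyl-transfer catalyst and any mixed anhydride is hydrolysed on work-up.

**Step 7**
Reactants: 8 (2R)-2-{[3,4-bis(tert-butoxycarbonyloxy)-2-formyl-5-methoxyphenyl]methyl}-4-ethoxy-4-oxobutanoic acid; 9 (4-bromo-2-methoxyphenoxy)(tert-butyl)dimethylsilane (used as its Grignard reagent)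
Product: 13 (2R,3R,4S)-3-(ethoxycarbonyl)-5,6-dihydroxy-4-(4-hydroxy-3-methoxyphenyl)-7-methoxy-1,2,3,4-tetrahydronaphthalene-2-carboxylic acid, via benzhydrol magnesium alkoxide 10 (not isolated), via o-quinone methide 11 (not isolated), via cyclised C7 carbonate 12 (not isolated)
Conditions: LiN(SiMe3)2 (1 equiv), THF, −78 °C; ArMgBr from 9 and Mg (1.1 equiv), −78 °C; LiN(i-Pr)2 (1.3 equiv), −78 °C; −78 → 0 °C; then NaOEt, EtOH, 23 °C (argon); 1 M HCl
Reagents that add atoms: none
Why: Proposed new method: the aryl Grignard reagent adds to the formyl carbon (C1) at −78 °C, the ester enolate (C2) is then generated beside the magnesium alkoxide, which does not yet transfer Boc at this temperature, and on warming the O8 Boc group moves to the C1 alkoxide and leaves as tert-butyl carbonate, unveiling an o-quinone methide (C8=O, C8a=C1) that the tethered enolate captures by conjugate addition. The closest known reaction type is the three-component cascade of o-OBoc salicylaldehydes (organometallic addition, O-to-O Boc transfer, β-elimination, then 1,4-addition of a second external nucleophile), together with enolate conjugate additions to quinone methides; what is new is a tethered ester enolate formed between the two stages. The only ring closed is the carbocycle, by a 6-(enolexo)-endo-trig conjugate addition at C1, which the aryl-stabilised, zwitterion-like methide should tolerate because C1 can twist out of the plane of ring B. C1 is controlled by the methide geometry and a chair-like transition state: the aryl group sits on the O8 side ((Z)-methide, away from the C4 methylene to avoid allylic strain), so it ends pseudo-equatorial and cis to the pseudo-equatorial C3 carboxylate, while C2 is set trans to both neighbours and, being α to the ester, is driven to this all-trans arrangement by the ethoxide treatment, which also removes the O7 carbonate and the aryl silyl ether. The selectivities needed are aldehyde addition before enolisation (the enolate is made only after the aldehyde is consumed, so no aldol closure), deprotonation at C2 and not C3 (C9 is a carboxylate, so only the ester enolises), and C–C closure through a six-membered ring in preference to carboxylate capture through a seven-membered ring.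

**Step 8**
Reactants: 13 (2R,3R,4S)-3-(ethoxycarbonyl)-5,6-dihydroxy-4-(4-hydroxy-3-methoxyphenyl)-7-methoxy-1,2,3,4-tetrahydronaphthalene-2-carboxylic acid
Product: 14 (6R,7R,8S)-8-(4-hydroxy-3-methoxyphenyl)-6,7-bis(hydroxymethyl)-3-methoxy-5,6,7,8-tetrahydronaphthalene-1,2-diol
Conditions: LiAlH4 (excess), THF, 0 → 65 °C; 1 M HCl work-up
Reagents that add atoms: none
Why: Hydride reduction of the carboxylic acid and the ethyl ester should give the two primary alcohols without touching C1, C2 or C3, excess reagent covering the three phenolic protons.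

**Compound list**

1 | 3-(3,4,5-trimethoxyphenyl)propanoic acid | COc1cc(CCC(=O)O)cc(OC)c1OC | starting material
2 | (S)-4-benzyl-1,3-oxazolidin-2-one | O=C1N[C@@H](Cc2ccccc2)CO1 | starting material
3 | (S)-4-benzyl-3-[3-(3,4,5-trimethoxyphenyl)propanoyl]-1,3-oxazolidin-2-one | COc1cc(CCC(=O)N2[C@@H](Cc3ccccc3)COC2=O)cc(OC)c1OC | intermediate
4 | ethyl (3R)-4-[(4S)-4-benzyl-2-oxo-1,3-oxazolidin-3-yl]-4-oxo-3-[(3,4,5-trimethoxyphenyl)methyl]butanoate | CCOC(=O)C[C@@H](Cc1cc(OC)c(OC)c(OC)c1)C(=O)N1[C@@H](Cc2ccccc2)COC1=O | intermediate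
5 | 1-benzyl 4-ethyl (2R)-2-[(3,4,5-trimethoxyphenyl)methyl]butanedioate | CCOC(=O)C[C@@H](Cc1cc(OC)c(OC)c(OC)c1)C(=O)OCc1ccccc1 | intermediate
6 | 1-benzyl 4-ethyl (2R)-2-[(2-formyl-3,4,5-trimethoxyphenyl)methyl]butanedioate | CCOC(=O)C[C@@H](Cc1cc(OC)c(OC)c(OC)c1C=O)C(=O)OCc1ccccc1 | intermediate
7 | (2R)-4-ethoxy-2-[(2-formyl-3,4-dihydroxy-5-methoxyphenyl)methyl]-4-oxobutanoic acid | CCOC(=O)C[C@@H](Cc1cc(OC)c(O)c(O)c1C=O)C(=O)O | intermediate
8 | (2R)-2-{[3,4-bis(tert-butoxycarbonyloxy)-2-formyl-5-methoxyphenyl]methyl}-4-ethoxy-4-oxobutanoic acid | CCOC(=O)C[C@@H](Cc1cc(OC)c(OC(=O)OC(C)(C)C)c(OC(=O)OC(C)(C)C)c1C=O)C(=O)O | intermediate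
9 | (4-bromo-2-methoxyphenoxy)(tert-butyl)dimethylsilane | COc1cc(Br)ccc1O[Si](C)(C)C(C)(C)C | starting material
10 | benzhydrol from aryl addition to 8 (both C1 epimers; formed as its magnesium alkoxide and lithium carboxylate) | CCOC(=O)C[C@@H](Cc1cc(OC)c(OC(=O)OC(C)(C)C)c(OC(=O)OC(C)(C)C)c1C(O)c1ccc(O[Si](C)(C)C(C)(C)C)c(OC)c1)C(=O)O | intermediate
11 | o-quinone methide (C8=O, C8a=C1) after Boc transfer and loss of tert-butyl carbonate (formed in the flask) | CCOC(=O)C[C@@H](CC1=CC(OC)=C(OC(=O)OC(C)(C)C)C(=O)C1=Cc1ccc(O[Si](C)(C)C(C)(C)C)c(OC)c1)C(=O)O | intermediate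
12 | cyclised tetralin with O7 carbonate and ring C silyl ether still in place (formed in the flask as its phenoxide) | COc1cc([C@H]2c3c(cc(OC)c(OC(=O)OC(C)(C)C)c3O)C[C@@H](C(=O)O)[C@@H]2C(=O)OCC)ccc1O[Si](C)(C)C(C)(C)C | intermediate
13 | (2R,3R,4S)-3-(ethoxycarbonyl)-5,6-dihydroxy-4-(4-hydroxy-3-methoxyphenyl)-7-methoxy-1,2,3,4-tetrahydronaphthalene-2-carboxylic acid | COc1cc([C@H]2c3c(cc(OC)c(O)c3O)C[C@@H](C(=O)O)[C@@H]2C(=O)OCC)ccc1O | intermediate
14 | (6R,7R,8S)-8-(4-hydroxy-3-methoxyphenyl)-6,7-bis(hydroxymethyl)-3-methoxy-5,6,7,8-tetrahydronaphthalene-1,2-diol | COc1cc([C@H]2c3c(cc(OC)c(O)c3O)C[C@@H](CO)[C@@H]2CO)ccc1O | target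

**Totals**

Total step count: 8. Longest linear sequence: 8 steps (1 → 14).

**Steps most likely to fail**

1. Step 7 (proposed new method). What may go wrong: Boc transfer may start before the ester enolate exists, so that the methide is captured by amine or oligomerises; the enolate may close onto unreacted aldehyde; or C2 may attack the wrong face of C1. Fallback (cationic instead of anionic closure, known reaction types), from 8 back to 13: the Grignard reagent from 9 is added at −78 °C and the mixture is quenched cold with acetic acid, so that benzhydrol 10 is isolated with both carbonates in place. In-situ-quench silylation (LiN(i-Pr)2, Me3SiCl, THF, −78 °C) converts the ester into its silyl ketene acetal, the benzhydrol into its silyl ether and the acid into its silyl ester in one operation (tris(trimethylsilyl) ketene acetal F1). Catalytic Me3SiOTf (or ZnBr2) in CH2Cl2 at −78 °C then ionises the doubly benzylic silyl ether and the ketene acetal closes C1–C2 by a Mukaiyama-type SN1 alkylation (cyclised bis-carbonate F2). NaOEt in EtOH removes both carbonates and the silyl ether and equilibrates C2, which returns the route at 13.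

2. Step 5. What may go wrong: ether cleavage may stop after O8 or go on to O6, and the benzyl ester may be cleaved incompletely. Fallback (stepwise, oxidative unmasking of O7), from 6 back to 7: chelation-controlled mono-demethylation with MgI2·OEt2 touches only the methoxy group ortho to the formyl group (C8 phenol F3). Oxidation with IBX gives the o-quinone with loss of the O7 methyl group (o-quinone F4), and Na2S2O4 reduces it to the catechol benzyl ester F5. Hydrogenolysis of the benzyl ester (H2, Pd on carbon, EtOAc) returns the route at 7.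

3. Step 6. What may go wrong: acylation of the carboxylate may compete with that of the hydrogen-bonded C8 hydroxyl (mixed anhydride, tert-butyl ester or lactone formation), leaving O8 unprotected. Fallback (temporary masking of the acid), from 7 back to 8: the acid alone is alkylated with allyl bromide and KHCO3 in DMF (allyl ester F6). Both phenols are then acylated under ordinary acyl-transfer catalysis with Boc2O, i-Pr2NEt and 4-dimethylaminopyridine (bis-carbonate allyl ester F7). The allyl group is removed with Pd(PPh3)4 and PhSiH3, which returns the route at 8.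

**Further compounds**

F1 | step 7 | tris(trimethylsilyl) ketene acetal of benzhydrol 10 (silyl ketene acetal, benzhydryl silyl ether, silyl ester) | CCOC(O[Si](C)(C)C)=C[C@@H](Cc1cc(OC)c(OC(=O)OC(C)(C)C)c(OC(=O)OC(C)(C)C)c1C(O[Si](C)(C)C)c1ccc(O[Si](C)(C)C(C)(C)C)c(OC)c1)C(=O)O[Si](C)(C)C
F2 | step 7 | cyclised tetralin with both aryl carbonates and the ring C silyl ether in place | COc1cc([C@H]2c3c(cc(OC)c(OC(=O)OC(C)(C)C)c3OC(=O)OC(C)(C)C)C[C@@H](C(=O)O)[C@@H]2C(=O)OCC)ccc1O[Si](C)(C)C(C)(C)C
F3 | step 5 | 1-benzyl 4-ethyl (2R)-2-[(2-formyl-3-hydroxy-4,5-dimethoxyphenyl)methyl]butanedioate | CCOC(=O)C[C@@H](Cc1cc(OC)c(OC)c(O)c1C=O)C(=O)OCc1ccccc1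
F4 | step 5 | o-quinone from oxidative demethylation of F3 | CCOC(=O)C[C@@H](CC1=C(C=O)C(=O)C(=O)C(OC)=C1)C(=O)OCc1ccccc1
F5 | step 5 | 1-benzyl 4-ethyl (2R)-2-[(2-formyl-3,4-dihydroxy-5-methoxyphenyl)methyl]butanedioate | CCOC(=O)C[C@@H](Cc1cc(OC)c(O)c(O)c1C=O)C(=O)OCc1ccccc1
F6 | step 6 | 1-allyl 4-ethyl (2R)-2-[(2-formyl-3,4-dihydroxy-5-methoxyphenyl)methyl]butanedioate | CCOC(=O)C[C@@H](Cc1cc(OC)c(O)c(O)c1C=O)C(=O)OCC=C
F7 | step 6 | 1-allyl 4-ethyl (2R)-2-{[3,4-bis(tert-butoxycarbonyloxy)-2-formyl-5-methoxyphenyl]methyl}butanedioate | CCOC(=O)C[C@@H](Cc1cc(OC)c(OC(=O)OC(C)(C)C)c(OC(=O)OC(C)(C)C)c1C=O)C(=O)OCC=C
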